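(The constants used here are assumed; no experiment stands behind them.)

The constants and charges set how much open intermediate stands at the end of each set-up.

    substrate → open intermediate (k1 = 3.7 × 10⁻⁴ s⁻¹)
    partner → second intermediate (k2 = 4.2 × 10⁻⁴ s⁻¹)
    open intermediate + second intermediate → target (k3 = 0.033 L mol⁻¹ s⁻¹)
    2 open intermediate → homo product (k4 = 0.024 L mol⁻¹ s⁻¹)
    second intermediate → side product (k5 = 3.7 × 10⁻⁴ s⁻¹)
    target ⇌ isomer of the product (K6 = 0.97, k6 = 1.2 × 10⁻⁴ s⁻¹)

| flask | substrate | partner | time | remark |
|---|---|---|---|---|
| Friday's | 0.050 M (fed, over 1.00 h) | 0.0350 M | 1.0 h | all but substrate at the start; substrate goes in evenly over 1.00 h, the run ends at 1.0 h |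
| Sunday's | 0.050 M | 0.0350 M (fed, over 1.00 h) | 1.0 h | a stirred flask in which partner is dosed at a steady rate over 1.00 h without added volume, worked up at 1.0 h |
| Thursday's | 0.050 M | 0.0350 M | 1.0 h | a closed flask charged with all of it at once and left for 1.0 h |
| Wednesday's | 0.050 M | 0.0350 M |  | a single well-mixed tank run continuously and read at steady state, 1.0 h in it on average |

- in percentages every species weighs as the substrate in it: one homo product counts as two
- a doubled species enters its step squared and goes two at a time
- the stated concentrations are those of everything mixed, before any reaction; amounts are the same in each set-up
- the feed brings no volume worth counting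
- run time (Friday's): 1.0 h

* the set-up with the highest amount of open intermediate at the outlet or at the end, in percent of the substrate put in ("none" if the first two lie within 2 percentage points) (Friday's / Sunday's / Thursday's / Wednesday's / none)
* amount of open intermediate at the outlet or at the end, in percent of the substrate put in, Friday's
* amount of open intermediate at the outlet or at the end, in percent of the substrate put in, Sunday's
* amount of open intermediate at the outlet or at the end, in percent of the substrate put in, Thursday's
* amount of open intermediate at the outlet or at the end, in percent of the substrate put in, Wednesday's

I work with F, the fraction of the substrate charge left as substrate, and not with what is made. Let x be open intermediate as a fraction of the charge, and k the opening constant, 1.3 h⁻¹. In Thursday's flask the supply starts at k and slows by the factor F, which is 26.4% at the end. The drain I count is the homo step, a·x², where a counts two open intermediate per turn: a = 8.64 h⁻¹. Where supply meets this drain stands the balance level, a steady-state approximation: the level at which the homo step removes what opening delivers. At full supply it is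

C = √(k/a) = 39.3%

The drain goes with the square, so a slowing by F lowers the level by √F:

x ≈ C·√F

Thursday's gives 20.2%, and Sunday's, with its substrate also charged at once, gives 20.2%. Both figures neglect the reaction with second intermediate, which lowers the level, while falling supply leaves the level trailing above its balance. In Friday's flask, evenly fed substrate leaves F = (1 − 26.4%)/(k·tf) = 55.3%, where tf is the dosing time. Its supply climbs from zero, so I claim a bound: 29.2%. I do not reckon Wednesday's tank, and with Friday's merely bounded I name no winner.

The forecast gives 20.4% for Friday's, 19.8% for Sunday's, 18.5% for Thursday's and 17.5% for Wednesday's, with best: none, since “Friday's and Sunday's are less than 2 points apart, so neither wins”. It sets Sunday's above Thursday's, where my balance level gives them the same figure.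

The simulation gives 20.5%, 19.8%, 18.5% and 17.5% in that order, and best: none. Friday's stands below its balance level. At 0.327 h in Friday's flask, the reaction with second intermediate used open intermediate 2.7 times faster than the homo step. At 1.00 h Friday's held 12.0% homo product beside 10.9% target, with 55.3% substrate.

Friday's flask read at 2.5 h has had no feed since tf, so F = 7.49% and C·√F = 10.8%. The simulation gives 7.49% substrate and 12.7% open intermediate there.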